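**Plan**
1. Locants follow cyclodeca[b]furan-2-one (lactone O1, C2=O, C3, C3a, C4–C11, C11a; the ether oxygen bridges C5 and C10). Retrosynthesis removes the C11 isovalerate and the C3 methylene, desaturates C7–C8, then cuts the ether bond O–C10 and the ring bond C5–C6 together. This opens the 11-oxabicyclo[4.4.1]undecane core to trans-lactone 14, which carries an aldehyde (C5), a C10–C11 epoxide and an (E)-allylsilane (C6–C8).
2. Enabling feature: the bridging oxygen joins C5 (aldehyde oxidation level) to C10, a methyl-bearing tertiary carbon whose neighbour C11 is oxygenated. That is the imprint of an aldehyde oxygen opening a C10–C11 epoxide; the resulting oxocarbenium carbon C5 is one bond from C6, so both oxepane rings, and with them the ten-membered carbocycle, can close around one cation.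
3. Further cuts: C3a–C4 (conjugate addition to a butenolide), C11a–C3a (alkynylation of an enal), C10–CH3 and C11–C11a (alkyne carbometalation/hydroxymethylation), C8–C9 (Claisen rearrangement).
4. Forward order: allylsilane chain from (R)-but-3-yn-2-ol → enal → propargylic alcohol → epoxide → butenolide → aldehyde arm → cascade (both oxepanes and the ten-membered ring) → hydrogenation, α-methylenation, acylation.
5. Stereochemistry: C6 from the silyl stereocentre (chiral-pool carbinol, Claisen chirality transfer, anti-SE2'); C11a by catalyst-controlled alkynylation; C11 and C10 by hydroxyl-directed epoxidation (C10 then inverted in the cascade); C3a by anti conjugate addition; C5 by the bridging tether.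

Key step: step 10

Remark: the (R,R)-ProPhenol–zinc catalyst is assumed to deliver the alkynyl group to the Re face of enal 8; if the sense is opposite, the (S,S)-ligand is used and nothing else changes.

**Step 1**
Reactants: 1 (2R)-but-3-yn-2-ol
Product: 2 (2R,3E)-4-[dimethyl(phenyl)silyl]but-3-en-2-ol
Conditions: PhMe2SiH, PtCl2 (1 mol%), XPhos (2-dicyclohexylphosphino-2',4',6'-triisopropylbiphenyl, 2 mol%), THF, 50 °C
Reagents that add atoms: dimethyl(phenyl)silane C[SiH](C)c1ccccc1
Why: Platinum-catalysed syn hydrosilylation of a terminal propargylic alcohol should place silicon on the terminal carbon to give the (E)-vinylsilane, and the carbinol stereocentre is not touched.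

**Step 2**
Reactants: 2 (2R,3E)-4-[dimethyl(phenyl)silyl]but-3-en-2-ol
Product: 3 methyl (3R,4E)-3-[dimethyl(phenyl)silyl]hex-4-enoate
Conditions: MeC(OMe)3, EtCO2H (5 mol%), xylenes, 140 °C, removal of MeOH
Reagents that add atoms: trimethyl orthoacetate CC(OC)(OC)OC
Why: Johnson–Claisen rearrangement through a chair transition state with the carbinol methyl equatorial transfers the carbinol chirality suprafacially to the new C–Si stereocentre (3R) and fixes the (E)-propenyl geometry.

**Step 3**
Reactants: 3 methyl (3R,4E)-3-[dimethyl(phenyl)silyl]hex-4-enoate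
Product: 5 [(4R,5E)-hept-5-en-1-yn-4-yl]dimethyl(phenyl)silane, via aldehyde 4 (not isolated)
Conditions: iBu2AlH (1.05 equiv), CH2Cl2, −78 °C; then MeOH, K2CO3, dimethyl (1-diazo-2-oxopropyl)phosphonate, −78 → 23 °C
Reagents that add atoms: dimethyl (1-diazo-2-oxopropyl)phosphonate CC(=O)C(=[N+]=[N-])P(=O)(OC)OC
Why: Low-temperature half-reduction of the ester followed in the same flask by Ohira–Bestmann (Seyferth–Gilbert) homologation gives the terminal alkyne, and the β-silyl stereocentre cannot epimerise because it is not α to the carbonyl.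

**Step 4**
Reactants: 5 [(4R,5E)-hept-5-en-1-yn-4-yl]dimethyl(phenyl)silane
Product: 7 (2E,5R,6E)-5-[dimethyl(phenyl)silyl]-3-methylocta-2,6-dien-1-ol, via alkenylalane 6 (not isolated)
Conditions: Me3Al (2.5 equiv), Cp2ZrCl2 (0.25 equiv), CH2Cl2, 0 → 23 °C; then (CH2O)n, THF, 0 → 40 °C; aq. potassium sodium tartrate
Reagents that add atoms: trimethylaluminium C[Al](C)C; paraformaldehyde (as formaldehyde) C=O
Why: Negishi zirconium-catalysed carboalumination adds methyl and aluminium syn across the terminal alkyne with methyl on the internal carbon, and hydroxymethylation of the alkenylalane with retention fixes the (E)-trisubstituted olefin.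

**Step 5**
Reactants: 7 (2E,5R,6E)-5-[dimethyl(phenyl)silyl]-3-methylocta-2,6-dien-1-ol
Product: 8 (2E,5R,6E)-5-[dimethyl(phenyl)silyl]-3-methylocta-2,6-dienal
Conditions: MnO2 (activated, excess), CH2Cl2, 23 °C
Reagents that add atoms: none
Why: Allylic oxidation with activated MnO2 should stop at the enal without isomerising the (E)-olefin or touching the allylsilane.

**Step 6**
Reactants: 8 (2E,5R,6E)-5-[dimethyl(phenyl)silyl]-3-methylocta-2,6-dienal
Product: 9 methyl (4S,5E,8R,9E)-8-[dimethyl(phenyl)silyl]-4-hydroxy-6-methylundeca-5,9-dien-2-ynoate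
Conditions: methyl propiolate (3 equiv), Me2Zn (3 equiv), (R,R)-ProPhenol ligand (20 mol%), Ph3P=O (40 mol%), toluene, 0–4 °C
Reagents that add atoms: methyl prop-2-ynoate C#CC(=O)OC
Why: Zinc–ProPhenol catalysed asymmetric alkynylation of an α,β-unsaturated aldehyde should deliver the zinc alkynylide to the Re face of the carbonyl and so set the carbinol centre (4S, the future C11a), the remote silyl stereocentre having no influence.

**Step 7**
Reactants: 9 methyl (4S,5E,8R,9E)-8-[dimethyl(phenyl)silyl]-4-hydroxy-6-methylundeca-5,9-dien-2-ynoate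
Product: 10 methyl (4R)-4-hydroxy-4-[(2S,3S)-3-{(2R,3E)-2-[dimethyl(phenyl)silyl]pent-3-en-1-yl}-3-methyloxiran-2-yl]but-2-ynoate
Conditions: VO(acac)2 (5 mol%), t-BuOOH (1.5 equiv, decane), CH2Cl2, 0 °C
Reagents that add atoms: tert-butyl hydroperoxide CC(C)(C)OO
Why: Hydroxyl-directed vanadium-catalysed epoxidation is chemoselective for the allylic-alcohol olefin (allylsilane and ynoate are left alone), and because the cis-methyl group enforces the H-eclipsed conformer (1,3-allylic strain) oxygen should be delivered syn to the hydroxyl to give the threo (2S,3S) epoxide.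

**Step 8**
Reactants: 10 methyl (4R)-4-hydroxy-4-[(2S,3S)-3-{(2R,3E)-2-[dimethyl(phenyl)silyl]pent-3-en-1-yl}-3-methyloxiran-2-yl]but-2-ynoate
Product: 12 (5R)-5-[(2S,3S)-3-{(2R,3E)-2-[dimethyl(phenyl)silyl]pent-3-en-1-yl}-3-methyloxiran-2-yl]furan-2(5H)-one, via Z-enoate 11 (not isolated)
Conditions: H2 (1 atm), Pd/CaCO3 poisoned with Pb(OAc)2 (Lindlar catalyst), quinoline, EtOAc, 23 °C; then SiO2, CH2Cl2, 23 °C
Reagents that add atoms: none
Why: Lindlar cis-semihydrogenation of the ynoate gives the (Z)-γ-hydroxy enoate, which should lactonise spontaneously to the butenolide with retention at the carbinol carbon because its C–O bond is not broken.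

**Step 9**
Reactants: 12 (5R)-5-[(2S,3S)-3-{(2R,3E)-2-[dimethyl(phenyl)silyl]pent-3-en-1-yl}-3-methyloxiran-2-yl]furan-2(5H)-one
Product: 14 2-{(2R,3R)-2-[(2S,3S)-3-{(2R,3E)-2-[dimethyl(phenyl)silyl]pent-3-en-1-yl}-3-methyloxiran-2-yl]-5-oxooxolan-3-yl}acetaldehyde, via enol ether 13 (not isolated)
Conditions: (E)-2-(2-ethoxyethenyl)-4,4,5,5-tetramethyl-1,3,2-dioxaborolane (2 equiv), [Rh(cod)OH]2 (3 mol%), 1,4-dioxane/H2O 10:1, 40 °C; then 0.5 M aq. oxalic acid (cat.), THF, 0 °C
Reagents that add atoms: (E)-2-(2-ethoxyethenyl)-4,4,5,5-tetramethyl-1,3,2-dioxaborolane CCO/C=C/B1OC(C)(C)C(C)(C)O1; water O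
Why: Rhodium-catalysed Hayashi–Miyaura conjugate addition of the alkenylboronate should occur on the butenolide face anti to the C5 substituent, setting the trans stereocentre (future C3a), and mild acid hydrolysis of the enol ether unveils the aldehyde arm.

**Step 10**
Reactants: 14 2-{(2R,3R)-2-[(2S,3S)-3-{(2R,3E)-2-[dimethyl(phenyl)silyl]pent-3-en-1-yl}-3-methyloxiran-2-yl]-5-oxooxolan-3-yl}acetaldehyde
Product: 17 (3aR,5R,6S,7Z,10R,11S,11aR)-11-hydroxy-6,10-dimethyl-3a,4,5,6,9,10,11,11a-octahydro-5,10-epoxycyclodeca[b]furan-2(3H)-one, via oxocarbenium triflate 15 (not isolated), via silyl ether 16 (not isolated)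
Conditions: Me3SiOTf (0.1 equiv), 2,6-di-tert-butyl-4-methylpyridine (0.2 equiv), 4 Å MS, CH2Cl2 (0.003 M), −78 → −30 °C; then 1 M HCl (cat.), THF/H2O, 0 °C
Reagents that add atoms: none
Why: Proposed new method: the silyl triflate activates the trisubstituted epoxide, the aldehyde oxygen opens it at the tertiary carbon C10 with inversion (7-endo-tet), and the seven-membered oxocarbenium ion 15 (which may rest as its internal acetal with O11 and re-ionise) is trapped by the tethered (E)-allylsilane in an SE2' Hosomi–Sakurai closure (7-endo-trig at C5) that forms C5–C6, closes the ten-membered carbocycle and releases PhMe2Si+, which silylates the next epoxide so that Me3SiOTf only initiates. The closest known reaction types are Lewis-acid opening of an epoxide by a carbonyl oxygen (epoxy carbonyl to bicyclic acetal, endo-selective epoxide cascades ending on a carbonyl group) and intramolecular allylsilane trapping of cyclic oxocarbenium ions to oxa-bridged medium rings; their union in one substrate to give an oxygen-bridged ten-membered ring has no direct precedent. C10 is set by stereospecific inversion of the (S)-epoxide carbon and C11 is retained, while C5 is fixed by the tether, because the allylsilane hangs from C10 and can reach only the oxocarbenium face cis to it. C6 follows from anti-SE2' attack on the (R)-allylsilane with (E)-olefin geometry, the chain lying inside so that the new C7=C8 bond is cis in the seven-membered ring, which places the C6 methyl on the exo face (6S). The step needs opening at the tertiary and not the secondary epoxide carbon, secured by the methyl-stabilised incipient cation and by inductive deactivation of C11 through the adjacent lactone C–O bond (the lactone carbonyl is held away from the epoxide by the ring), and it needs intramolecular allylation, secured by high dilution and by the hindered base that suppresses protodesilylation. If allylation of the activated aldehyde came first, transannular opening of the epoxide by the new silyl ether would form the same two bonds.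

**Step 11**
Reactants: 17 (3aR,5R,6S,7Z,10R,11S,11aR)-11-hydroxy-6,10-dimethyl-3a,4,5,6,9,10,11,11a-octahydro-5,10-epoxycyclodeca[b]furan-2(3H)-one
Product: 18 (3aR,5R,6S,10R,11S,11aR)-11-hydroxy-6,10-dimethyldecahydro-5,10-epoxycyclodeca[b]furan-2(3H)-one
Conditions: H2 (1 atm), Pd/C (10%), EtOAc, 23 °C
Reagents that add atoms: none
Why: Heterogeneous catalytic hydrogenation of the cis-disubstituted C7=C8 olefin creates no stereocentre and should leave the lactone, the bridging ether and the alcohol intact.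

**Step 12**
Reactants: 18 (3aR,5R,6S,10R,11S,11aR)-11-hydroxy-6,10-dimethyldecahydro-5,10-epoxycyclodeca[b]furan-2(3H)-one
Product: 21 (3aR,5R,6S,10R,11S,11aR)-11-hydroxy-6,10-dimethyl-3-methylidenedecahydro-5,10-epoxycyclodeca[b]furan-2(3H)-one, via Mannich base 19 (not isolated), via ammonium iodide 20 (not isolated)
Conditions: LiN(iPr)2 (2.3 equiv), THF, −78 °C; CH2=NMe2+ I−, −78 → 23 °C; then MeI, MeOH, 23 °C; then NaHCO3 (aq), CH2Cl2, 23 °C
Reagents that add atoms: N,N-dimethylmethyleneiminium iodide (Eschenmoser's salt) C=[N+](C)C.[I-]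
Why: Mannich aminomethylation of the lactone enolate (the second equivalent of base covers the free hydroxyl), N-methylation and β-elimination of trimethylamine install the exocyclic methylene, and the transient C3 stereocentre is erased.

**Step 13**
Reactants: 21 (3aR,5R,6S,10R,11S,11aR)-11-hydroxy-6,10-dimethyl-3-methylidenedecahydro-5,10-epoxycyclodeca[b]furan-2(3H)-one
Product: 22 (3aR,5R,6S,10R,11S,11aR)-6,10-dimethyl-3-methylidene-2-oxododecahydro-5,10-epoxycyclodeca[b]furan-11-yl 3-methylbutanoate (CNP0274454.1)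
Conditions: (iPrCH2CO)2O (3 equiv), 4-(dimethylamino)pyridine (0.5 equiv), Et3N, CH2Cl2, 23–40 °C
Reagents that add atoms: 3-methylbutanoic anhydride CC(C)CC(=O)OC(=O)CC(C)C
Why: Nucleophile-catalysed (Steglich-type) acylation of the hindered secondary alcohol leaves the C11–O bond intact, so the configuration is retained, and the α-methylene lactone tolerates these mild conditions.

**Compound list**
1 | (2R)-but-3-yn-2-ol | C[C@@H](O)C#C | starting material
2 | (2R,3E)-4-[dimethyl(phenyl)silyl]but-3-en-2-ol | C[C@@H](O)/C=C/[Si](C)(C)c1ccccc1 | intermediate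
3 | methyl (3R,4E)-3-[dimethyl(phenyl)silyl]hex-4-enoate | C/C=C/[C@@H](CC(=O)OC)[Si](C)(C)c1ccccc1 | intermediate
4 | (3R,4E)-3-[dimethyl(phenyl)silyl]hex-4-enal | C/C=C/[C@@H](CC=O)[Si](C)(C)c1ccccc1 | intermediate (not isolated)
5 | [(4R,5E)-hept-5-en-1-yn-4-yl]dimethyl(phenyl)silane | C/C=C/[C@@H](CC#C)[Si](C)(C)c1ccccc1 | intermediate
6 | {(1E,4R,5E)-4-[dimethyl(phenyl)silyl]-2-methylhepta-1,5-dien-1-yl}dimethylalumane | C/C=C/[C@@H](C/C(C)=C/[Al](C)C)[Si](C)(C)c1ccccc1 | intermediate (not isolated)
7 | (2E,5R,6E)-5-[dimethyl(phenyl)silyl]-3-methylocta-2,6-dien-1-ol | C/C=C/[C@@H](C/C(C)=C/CO)[Si](C)(C)c1ccccc1 | intermediate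
8 | (2E,5R,6E)-5-[dimethyl(phenyl)silyl]-3-methylocta-2,6-dienal | C/C=C/[C@@H](C/C(C)=C/C=O)[Si](C)(C)c1ccccc1 | intermediate
9 | methyl (4S,5E,8R,9E)-8-[dimethyl(phenyl)silyl]-4-hydroxy-6-methylundeca-5,9-dien-2-ynoate | C/C=C/[C@@H](C/C(C)=C/[C@H](O)C#CC(=O)OC)[Si](C)(C)c1ccccc1 | intermediate
10 | methyl (4R)-4-hydroxy-4-[(2S,3S)-3-{(2R,3E)-2-[dimethyl(phenyl)silyl]pent-3-en-1-yl}-3-methyloxiran-2-yl]but-2-ynoate | COC(=O)C#C[C@@H](O)[C@@H]1O[C@@]1(C)C[C@H](/C=C/C)[Si](C)(C)c2ccccc2 | intermediate
11 | methyl (2Z,4R)-4-hydroxy-4-[(2S,3S)-3-{(2R,3E)-2-[dimethyl(phenyl)silyl]pent-3-en-1-yl}-3-methyloxiran-2-yl]but-2-enoate | COC(=O)/C=C\[C@@H](O)[C@@H]1O[C@@]1(C)C[C@H](/C=C/C)[Si](C)(C)c2ccccc2 | intermediate (not isolated)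
12 | (5R)-5-[(2S,3S)-3-{(2R,3E)-2-[dimethyl(phenyl)silyl]pent-3-en-1-yl}-3-methyloxiran-2-yl]furan-2(5H)-one | O=C1C=C[C@@H](O1)[C@@H]2O[C@@]2(C)C[C@H](/C=C/C)[Si](C)(C)c3ccccc3 | intermediate
13 | (4S,5R)-4-[(E)-2-ethoxyethenyl]-5-[(2S,3S)-3-{(2R,3E)-2-[dimethyl(phenyl)silyl]pent-3-en-1-yl}-3-methyloxiran-2-yl]oxolan-2-one | CCO/C=C/[C@@H]1CC(=O)O[C@H]1[C@@H]2O[C@@]2(C)C[C@H](/C=C/C)[Si](C)(C)c3ccccc3 | intermediate (not isolated)
14 | 2-{(2R,3R)-2-[(2S,3S)-3-{(2R,3E)-2-[dimethyl(phenyl)silyl]pent-3-en-1-yl}-3-methyloxiran-2-yl]-5-oxooxolan-3-yl}acetaldehyde | O=CC[C@@H]1CC(=O)O[C@H]1[C@@H]2O[C@@]2(C)C[C@H](/C=C/C)[Si](C)(C)c3ccccc3 | intermediate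
15 | seven-membered oxocarbenium triflate (C5H=O(+)–C10) fused trans to the γ-lactone; C10 (R) carries methyl and the (2R,3E)-2-[dimethyl(phenyl)silyl]pent-3-en-1-yl chain, C11 (S) carries OSiMe2Ph | C1C(=O)O[C@@H]2[C@@H]1CC=[O+][C@](C)(C[C@H](/C=C/C)[Si](C)(C)c3ccccc3)[C@H]2O[Si](C)(C)c4ccccc4.[O-]S(=O)(=O)C(F)(F)F | intermediate (not isolated)
16 | (3aR,5R,6S,7Z,10R,11S,11aR)-11-{[dimethyl(phenyl)silyl]oxy}-6,10-dimethyl-3a,4,5,6,9,10,11,11a-octahydro-5,10-epoxycyclodeca[b]furan-2(3H)-one | C1C(=O)O[C@@H]2[C@@H]1C[C@H]3O[C@](C)(C/C=C\[C@@H]3C)[C@H]2O[Si](C)(C)c4ccccc4 | intermediate (not isolated)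
17 | (3aR,5R,6S,7Z,10R,11S,11aR)-11-hydroxy-6,10-dimethyl-3a,4,5,6,9,10,11,11a-octahydro-5,10-epoxycyclodeca[b]furan-2(3H)-one | C1C(=O)O[C@@H]2[C@@H]1C[C@H]3O[C@](C)(C/C=C\[C@@H]3C)[C@H]2O | intermediate
18 | (3aR,5R,6S,10R,11S,11aR)-11-hydroxy-6,10-dimethyldecahydro-5,10-epoxycyclodeca[b]furan-2(3H)-one | C1C(=O)O[C@@H]2[C@@H]1C[C@H]3O[C@](C)(CCC[C@@H]3C)[C@H]2O | intermediate
19 | (3S,3aR,5R,6S,10R,11S,11aR)-3-[(dimethylamino)methyl]-11-hydroxy-6,10-dimethyldecahydro-5,10-epoxycyclodeca[b]furan-2(3H)-one (3S expected, trans to C4; erased in the elimination) | CN(C)C[C@H]1C(=O)O[C@@H]2[C@@H]1C[C@H]3O[C@](C)(CCC[C@@H]3C)[C@H]2O | intermediate (not isolated)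
20 | N-methyl quaternary ammonium iodide of 19 | C[N+](C)(C)C[C@H]1C(=O)O[C@@H]2[C@@H]1C[C@H]3O[C@](C)(CCC[C@@H]3C)[C@H]2O.[I-] | intermediate (not isolated)
21 | (3aR,5R,6S,10R,11S,11aR)-11-hydroxy-6,10-dimethyl-3-methylidenedecahydro-5,10-epoxycyclodeca[b]furan-2(3H)-one | C=C1C(=O)O[C@@H]2[C@@H]1C[C@H]3O[C@](C)(CCC[C@@H]3C)[C@H]2O | intermediate
22 | (3aR,5R,6S,10R,11S,11aR)-6,10-dimethyl-3-methylidene-2-oxododecahydro-5,10-epoxycyclodeca[b]furan-11-yl 3-methylbutanoate | C=C1C(=O)O[C@@H]2[C@@H]1C[C@H]1O[C@](C)(CCC[C@@H]1C)[C@H]2OC(=O)CC(C)C | target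

Total step count: 13
Longest linear sequence: 13 steps (1 → 22)

**Steps most likely to fail**

1. Step 10 (proposed new method). What may go wrong: opening of the activated epoxide at the secondary carbon (a six-membered oxocarbenium ion and the wrong relative configuration at C10 and C11), 1,2-hydride shift of the epoxide to a ketone, stalling at the internal acetal, or protodesilylation before the C–C bond forms. The fallback uses known chemistry and splits the event into two separately precedented stages. It sets out from 14: catalytic camphorsulfonic acid in CH2Cl2 at 0 °C should isomerise the epoxy aldehyde to the internal bicyclic acetal of 14 F1 (the classical epoxy-carbonyl to 6,8-dioxabicyclo[3.2.1]octane conversion, aldehyde oxygen to C10 with inversion). Isolated F1 is then treated with TiCl4 (1.1 equiv) in CH2Cl2 at −78 °C, an established Lewis-acid acetal–allylsilane cyclisation in which the C5–O11 bond ionises and the tethered allylsilane attacks C5 anti to the departing oxygen. Aqueous work-up brings the route back at 17.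

2. Step 7. What may go wrong: low diastereofacial selectivity, because the slim alkynyl substituent on the carbinol carbon exerts little 1,3-allylic strain in the erythro transition state, and over-oxidation of the doubly activated carbinol to the ynone. The fallback sets the epoxide by reagent control before the carbinol centre exists. It sets out from 7: Sharpless asymmetric epoxidation (Ti(OiPr)4, L-(+)-diethyl tartrate, t-BuOOH, 4 Å MS, CH2Cl2, −20 °C) should give [(2S,3S)-3-{(2R,3E)-2-[dimethyl(phenyl)silyl]pent-3-en-1-yl}-3-methyloxiran-2-yl]methanol F2. Dess–Martin periodinane with NaHCO3 in CH2Cl2 then gives (2R,3S)-3-{(2R,3E)-2-[dimethyl(phenyl)silyl]pent-3-en-1-yl}-3-methyloxirane-2-carbaldehyde F3. Catalyst-controlled zinc–ProPhenol alkynylation of F3 with methyl propiolate and Me2Zn then sets the carbinol centre, and the route comes back at 10.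

3. Step 9. What may go wrong: γ-deprotonation of the butenolide followed by β-elimination that opens the neighbouring epoxide, incomplete anti facial selectivity, and acid-induced opening of the epoxide during enol-ether hydrolysis. The fallback introduces the two-carbon arm as a vinyl group and adjusts the oxidation level afterwards. It sets out from 12: vinyl cuprate addition (CH2=CHMgBr, CuBr·SMe2, Me3SiCl, THF, −78 °C) anti to the C5 substituent should give (4S,5R)-4-ethenyl-5-[(2S,3S)-3-{(2R,3E)-2-[dimethyl(phenyl)silyl]pent-3-en-1-yl}-3-methyloxiran-2-yl]oxolan-2-one F4. Hydroboration selective for the monosubstituted olefin (9-BBN, THF; then NaBO3·4H2O) gives (4R,5R)-4-(2-hydroxyethyl)-5-[(2S,3S)-3-{(2R,3E)-2-[dimethyl(phenyl)silyl]pent-3-en-1-yl}-3-methyloxiran-2-yl]oxolan-2-one F5. Dess–Martin oxidation of F5 brings the route back at 14.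

**Further compounds**
F1 | step 10 | internal bicyclic acetal of 14: acetal carbon C5 bonded to the C10 ether oxygen and to the C11 oxygen (6,8-dioxabicyclo[3.2.1]octane fused to the γ-lactone), allylsilane chain intact | C1C(=O)O[C@@H]2[C@@H]1C[C@@H]3O[C@](C)(C[C@H](/C=C/C)[Si](C)(C)c4ccccc4)[C@H]2O3
F2 | step 7 | [(2S,3S)-3-{(2R,3E)-2-[dimethyl(phenyl)silyl]pent-3-en-1-yl}-3-methyloxiran-2-yl]methanol | OC[C@@H]1O[C@@]1(C)C[C@H](/C=C/C)[Si](C)(C)c2ccccc2
F3 | step 7 | (2R,3S)-3-{(2R,3E)-2-[dimethyl(phenyl)silyl]pent-3-en-1-yl}-3-methyloxirane-2-carbaldehyde | O=C[C@@H]1O[C@@]1(C)C[C@H](/C=C/C)[Si](C)(C)c2ccccc2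
F4 | step 9 | (4S,5R)-4-ethenyl-5-[(2S,3S)-3-{(2R,3E)-2-[dimethyl(phenyl)silyl]pent-3-en-1-yl}-3-methyloxiran-2-yl]oxolan-2-one | C=C[C@@H]1CC(=O)O[C@H]1[C@@H]2O[C@@]2(C)C[C@H](/C=C/C)[Si](C)(C)c3ccccc3
F5 | step 9 | (4R,5R)-4-(2-hydroxyethyl)-5-[(2S,3S)-3-{(2R,3E)-2-[dimethyl(phenyl)silyl]pent-3-en-1-yl}-3-methyloxiran-2-yl]oxolan-2-one | OCC[C@@H]1CC(=O)O[C@H]1[C@@H]2O[C@@]2(C)C[C@H](/C=C/C)[Si](C)(C)c3ccccc3
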